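**Plan**

1. Numbering: C1 (alkyne CH) to C15 (CH3) along the chain of the target, ring oxygen between C7 and C12; the target is 3Z,6S,7S,12R,13S with a 2,7-cis oxepene. Late cuts: C13–Br (from the 13R alcohol, inversion), the acetate, C2–C3 plus the C3=C4 π-bond (silyl diyne, cis semi-reduction), C5–C6 (propargylation of a C6 aldehyde) and C13–C14 (ethyl onto a C13 acyl group).
2. What remains is a cis-2,7-diacyl oxepene. Its C7–O–C12 unit, flanked by the acyl carbons C6 and C13, is a double α-alkoxy enolate donor, and the ring's cis-but-2-ene-1,4-diyl unit C8–C9=C10–C11 is a double allylic acceptor. Both ring C–C bonds (C11–C12 and C7–C8) are therefore cut in one operation, back to a diglycolic acid derivative and (Z)-1-chloro-4-iodobut-2-ene.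
3. Forward: diglycolic anhydride → amide acid → acyl oxazolidinone; a one-pot double alkylation closes the only ring; then the C13 arm (thioester → ethyl ketone → alcohol), the C6 arm (amide → aldehyde → homopropargyl alcohol → diyne → Z-enyne), the acetate, and the bromide last.
4. Stereochemistry: C12 from the oxazolidinone auxiliary; C7 from C12 in the ring closure (2,7-cis); C13 by Felkin–Anh hydride reduction, then SN2 inversion by bromide; C6 by magnesium-chelate-controlled propargylation; C3=C4 Z by cis semi-reduction; C9=C10 Z carried in from cis-1,4-dichlorobut-2-ene.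

Key step: step 4

**Route**

Step 1
Reactants: 1 diglycolic anhydride (1,4-dioxane-2,6-dione)
Product: 2 [2-(dimethylamino)-2-oxoethoxy]acetic acid
Conditions: Me2NH (2.0 M in THF, 1.0 equiv), CH2Cl2, 0 °C → rt
Reagents that add atoms: dimethylamine, CNC
Why: Aminolysis of a cyclic anhydride should stop at the mono-amide acid because the carboxylate that forms is not acylating; no stereocentre is involved.

Step 2
Reactants: 2 [2-(dimethylamino)-2-oxoethoxy]acetic acid; 3 (4S)-4-benzyl-5,5-dimethyl-1,3-oxazolidin-2-one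
Product: 5 (4S)-4-benzyl-3-{[2-(dimethylamino)-2-oxoethoxy]acetyl}-5,5-dimethyl-1,3-oxazolidin-2-one, via pivalic mixed anhydride 4 (not isolated)
Conditions: t-BuCOCl, Et3N, THF, −20 °C; then 3, LiCl, rt
Reagents that add atoms: none
Why: N-acylation of the oxazolidinone through a mixed anhydride (LiCl/Et3N acylation) should occur at the less hindered alkoxyacetyl carbonyl, the tertiary amide being inert.

Step 3
Reactants: 6 cis-1,4-dichlorobut-2-ene
Product: 7 (Z)-1-chloro-4-iodobut-2-ene
Conditions: NaI (1.0 equiv), 6 (3 equiv), acetone, 0 °C, dark; NaCl filtered off, excess 6 removed in vacuo, 7 used at once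
Reagents that add atoms: sodium iodide, [Na+].[I-]
Why: Finkelstein exchange with a deficit of iodide on an excess of the symmetric dichloride should give mainly the mono-iodide by SN2 at the primary allylic carbon, with the Z-geometry kept at low temperature in the dark.

Step 4
Reactants: 5 (4S)-4-benzyl-3-{[2-(dimethylamino)-2-oxoethoxy]acetyl}-5,5-dimethyl-1,3-oxazolidin-2-one; 7 (Z)-1-chloro-4-iodobut-2-ene
Product: 9 (2S,7R)-7-{[(4S)-4-benzyl-5,5-dimethyl-2-oxo-1,3-oxazolidin-3-yl]carbonyl}-N,N-dimethyl-2,3,6,7-tetrahydrooxepine-2-carboxamide, via monoalkylated chloro imide 8 (not isolated)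
Conditions: NaN(SiMe3)2 (1.1 equiv), THF, −78 °C; 7 (0.95 equiv), −78 → −45 °C; dilution with THF, KN(SiMe3)2 (1.2 equiv), −78 → −40 °C; aq. NH4Cl
Reagents that add atoms: none
Why: NaN(SiMe3)2 removes only the more acidic imide α-proton of 5, and the sodium-chelated Z-enolate displaces iodide from 7 by SN2 on the face away from the benzyl group of the auxiliary (oxazolidinone glycolate alkylation), which forms C11–C12 and sets C12 as R in 8. KN(SiMe3)2 then enolises the O–CH2–CONMe2 unit and the amide enolate carbon displaces the allylic chloride at C8 by SN2, which forms C7–C8; the closest known reaction type is the intramolecular alkylation of α-alkoxy N,N-dimethylamide enolates by Z-allylic chlorides, used for 2,7-cis-oxepenes. The oxepene ring closes in the 7-exo-tet mode. C7 is controlled by C12: the C12–H bond eclipses the enolate plane to avoid allylic 1,3-strain, so the tether reaches the enolate face that puts the carboxamide at C7 cis to the acyl group at C12 (7S). The step needs site selectivity between the two enolisable positions, which rests on the acidity gap between imide and amide in the first stage and, in the second, on the allylic 1,3-strain that disfavours enolisation of the now tertiary imide α-C–H, while the 5,5-dimethyl group shields the ring carbonyl of the auxiliary from the amide enolate. It also needs iodide-before-chloride selectivity on 7 (leaving-group ability), SN2 over SN2′ closure (attack at the primary allylic carbon held close by the Z-olefin) and closure over intermolecular alkylation (7 is the limiting reagent, so no allylic iodide is left, and the second stage is run dilute).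

Step 5
Reactants: 9 (2S,7R)-7-{[(4S)-4-benzyl-5,5-dimethyl-2-oxo-1,3-oxazolidin-3-yl]carbonyl}-N,N-dimethyl-2,3,6,7-tetrahydrooxepine-2-carboxamide
Product: 10 S-ethyl (2R,7S)-7-(dimethylcarbamoyl)-2,3,6,7-tetrahydrooxepine-2-carbothioate
Conditions: EtSH, n-BuLi, THF, 0 °C
Reagents that add atoms: ethanethiol (as its lithium thiolate), CCS
Why: Transthioesterification by a weakly basic thiolate should cleave the exocyclic imide carbonyl only (the gem-dimethyl group blocks the ring carbonyl), leaving the tertiary amide and both α-stereocentres untouched.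

Step 6
Reactants: 10 S-ethyl (2R,7S)-7-(dimethylcarbamoyl)-2,3,6,7-tetrahydrooxepine-2-carbothioate
Product: 11 (2S,7R)-N,N-dimethyl-7-propanoyl-2,3,6,7-tetrahydrooxepine-2-carboxamide
Conditions: EtZnI, PdCl2(PPh3)2 (5 mol%), toluene, rt
Reagents that add atoms: ethylzinc iodide, CC[Zn]I
Why: Fukuyama coupling (insertion of zerovalent palladium into the C–S bond, transmetallation from zinc, reductive elimination) should give the ethyl ketone under neutral conditions that neither touch the amide nor epimerise C12.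

Step 7
Reactants: 11 (2S,7R)-N,N-dimethyl-7-propanoyl-2,3,6,7-tetrahydrooxepine-2-carboxamide
Product: 12 (2S,7R)-7-[(1R)-1-hydroxypropyl]-N,N-dimethyl-2,3,6,7-tetrahydrooxepine-2-carboxamide
Conditions: LiBH(s-Bu)3, THF, −78 °C
Reagents that add atoms: none
Why: Felkin–Anh reduction of an α-alkoxy ketone by a bulky, non-chelating hydride, which attacks anti to the C12–O bond and past the C12–H, should set C13 as R (syn to the ring oxygen) without touching the amide or the olefin.

Step 8
Reactants: 12 (2S,7R)-7-[(1R)-1-hydroxypropyl]-N,N-dimethyl-2,3,6,7-tetrahydrooxepine-2-carboxamide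
Product: 13 (2S,7R)-N,N-dimethyl-7-[(1R)-1-(triethylsilyloxy)propyl]-2,3,6,7-tetrahydrooxepine-2-carboxamide
Conditions: Et3SiCl, imidazole, DMF, 0 °C → rt
Reagents that add atoms: chlorotriethylsilane, CC[Si](Cl)(CC)CC
Why: Silyl ether formation masks the C13 hydroxyl so that the C6 aldehyde made next cannot close a bridged lactol, and so that only the C6 hydroxyl is acetylated later.

Step 9
Reactants: 13 (2S,7R)-N,N-dimethyl-7-[(1R)-1-(triethylsilyloxy)propyl]-2,3,6,7-tetrahydrooxepine-2-carboxamide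
Product: 14 (2S,7R)-7-[(1R)-1-(triethylsilyloxy)propyl]-2,3,6,7-tetrahydrooxepine-2-carbaldehyde
Conditions: Cp2Zr(H)Cl (1.5 equiv), THF, rt, 20 min; aqueous work-up; crude aldehyde used directly
Reagents that add atoms: none
Why: Reduction of a tertiary amide by the zirconium hydride stops at a zirconated hemiaminal that releases the aldehyde only on work-up, and it should be faster than hydrozirconation of the 1,2-disubstituted ring olefin and neutral enough to keep C7 intact.

Step 10
Reactants: 14 (2S,7R)-7-[(1R)-1-(triethylsilyloxy)propyl]-2,3,6,7-tetrahydrooxepine-2-carbaldehyde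
Product: 15 (1S)-1-{(2S,7R)-7-[(1R)-1-(triethylsilyloxy)propyl]-2,3,6,7-tetrahydrooxepin-2-yl}but-3-yn-1-ol
Conditions: MgBr2·OEt2 (3 equiv), CH2Cl2, −78 °C; CH2=C=CHSnBu3, −78 → −20 °C
Reagents that add atoms: tributyl(propa-1,2-dien-1-yl)stannane, C=C=C[Sn](CCCC)(CCCC)CCCC
Why: Chelation-controlled SE2′ propargylation: magnesium bridges the aldehyde oxygen and the ring oxygen, and the allenylstannane attacks the face away from the ring CH2 (C8), which should set C6 as S (syn to the ring oxygen).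

Step 11
Reactants: 15 (1S)-1-{(2S,7R)-7-[(1R)-1-(triethylsilyloxy)propyl]-2,3,6,7-tetrahydrooxepin-2-yl}but-3-yn-1-ol
Product: 16 (1S)-1-{(2S,7R)-7-[(1R)-1-(triethylsilyloxy)propyl]-2,3,6,7-tetrahydrooxepin-2-yl}-6-(triisopropylsilyl)hexa-3,5-diyn-1-ol
Conditions: (i-Pr)3SiC≡CBr, CuCl (10 mol%), NH2OH·HCl, 30% aq. n-BuNH2, CH2Cl2, 0 °C
Reagents that add atoms: (bromoethynyl)triisopropylsilane, BrC#C[Si](C(C)C)(C(C)C)C(C)C
Why: Cadiot–Chodkiewicz coupling of the terminal alkyne with a bromoalkyne should give the unsymmetrical silyl-capped diyne in the presence of the free hydroxyl, the silyl ether and the ring olefin.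

Step 12
Reactants: 16 (1S)-1-{(2S,7R)-7-[(1R)-1-(triethylsilyloxy)propyl]-2,3,6,7-tetrahydrooxepin-2-yl}-6-(triisopropylsilyl)hexa-3,5-diyn-1-ol
Product: 17 (1S,3Z)-1-{(2S,7R)-7-[(1R)-1-(triethylsilyloxy)propyl]-2,3,6,7-tetrahydrooxepin-2-yl}-6-(triisopropylsilyl)hex-3-en-5-yn-1-ol
Conditions: Zn dust activated with Cu(OAc)2 and AgNO3, MeOH/H2O (1:1), 40 °C
Reagents that add atoms: none
Why: Activated-zinc cis semi-reduction of a conjugated triple bond should act on C3≡C4 (conjugation-activated, assisted by the homopropargylic hydroxyl), while the silyl-capped triple bond and the isolated ring olefin are not reduced; cis delivery of two hydrogens gives the 3Z olefin.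

Step 13
Reactants: 17 (1S,3Z)-1-{(2S,7R)-7-[(1R)-1-(triethylsilyloxy)propyl]-2,3,6,7-tetrahydrooxepin-2-yl}-6-(triisopropylsilyl)hex-3-en-5-yn-1-ol
Product: 18 (1S,3Z)-1-{(2S,7R)-7-[(1R)-1-(triethylsilyloxy)propyl]-2,3,6,7-tetrahydrooxepin-2-yl}-6-(triisopropylsilyl)hex-3-en-5-yn-1-yl acetate
Conditions: Ac2O, pyridine, DMAP (cat.), CH2Cl2, rt
Reagents that add atoms: acetic anhydride, CC(=O)OC(C)=O
Why: Acylation of the only free hydroxyl (C6) under nucleophilic catalysis, with retention at C6.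

Step 14
Reactants: 18 (1S,3Z)-1-{(2S,7R)-7-[(1R)-1-(triethylsilyloxy)propyl]-2,3,6,7-tetrahydrooxepin-2-yl}-6-(triisopropylsilyl)hex-3-en-5-yn-1-yl acetate
Product: 19 (1S,3Z)-1-{(2S,7R)-7-[(1R)-1-hydroxypropyl]-2,3,6,7-tetrahydrooxepin-2-yl}hex-3-en-5-yn-1-yl acetate
Conditions: Bu4NF (2.5 equiv), THF, 0 °C
Reagents that add atoms: none
Why: Fluoride cleaves both the Si–C(sp) bond and the triethylsilyl ether in one operation, and the acetate should survive a short exposure at 0 °C.

Step 15
Reactants: 19 (1S,3Z)-1-{(2S,7R)-7-[(1R)-1-hydroxypropyl]-2,3,6,7-tetrahydrooxepin-2-yl}hex-3-en-5-yn-1-yl acetate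
Product: 20 (1S,3Z)-1-{(2S,7R)-7-[(1S)-1-bromopropyl]-2,3,6,7-tetrahydrooxepin-2-yl}hex-3-en-5-yn-1-yl acetate
Conditions: CBr4, P(n-C8H17)3, toluene, 70 °C
Reagents that add atoms: carbon tetrabromide, BrC(Br)(Br)Br
Why: Appel-type bromination: the alkoxyphosphonium ion is displaced by bromide in an SN2 step, so the 13R alcohol should give the 13S bromide with inversion, the enyne and acetate being inert.

**Compound list**

1 | diglycolic anhydride (1,4-dioxane-2,6-dione) | O=C1COCC(=O)O1 | starting material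
2 | [2-(dimethylamino)-2-oxoethoxy]acetic acid | CN(C)C(=O)COCC(=O)O | intermediate
3 | (4S)-4-benzyl-5,5-dimethyl-1,3-oxazolidin-2-one | CC1(C)OC(=O)N[C@H]1Cc1ccccc1 | starting material
4 | [2-(dimethylamino)-2-oxoethoxy]acetic pivalic anhydride | CN(C)C(=O)COCC(=O)OC(=O)C(C)(C)C | intermediate
5 | (4S)-4-benzyl-3-{[2-(dimethylamino)-2-oxoethoxy]acetyl}-5,5-dimethyl-1,3-oxazolidin-2-one | CN(C)C(=O)COCC(=O)N1C(=O)OC(C)(C)[C@@H]1Cc1ccccc1 | intermediate
6 | cis-1,4-dichlorobut-2-ene | ClC/C=C\CCl | starting material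
7 | (Z)-1-chloro-4-iodobut-2-ene | ClC/C=C\CI | intermediate
8 | (4S)-4-benzyl-3-{(2R,4Z)-6-chloro-2-[2-(dimethylamino)-2-oxoethoxy]hex-4-enoyl}-5,5-dimethyl-1,3-oxazolidin-2-one | CN(C)C(=O)CO[C@H](C/C=C\CCl)C(=O)N1C(=O)OC(C)(C)[C@@H]1Cc1ccccc1 | intermediate
9 | (2S,7R)-7-{[(4S)-4-benzyl-5,5-dimethyl-2-oxo-1,3-oxazolidin-3-yl]carbonyl}-N,N-dimethyl-2,3,6,7-tetrahydrooxepine-2-carboxamide | CN(C)C(=O)[C@@H]1CC=CC[C@H](C(=O)N2C(=O)OC(C)(C)[C@@H]2Cc2ccccc2)O1 | intermediate
10 | S-ethyl (2R,7S)-7-(dimethylcarbamoyl)-2,3,6,7-tetrahydrooxepine-2-carbothioate | CN(C)C(=O)[C@@H]1CC=CC[C@H](C(=O)SCC)O1 | intermediate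
11 | (2S,7R)-N,N-dimethyl-7-propanoyl-2,3,6,7-tetrahydrooxepine-2-carboxamide | CN(C)C(=O)[C@@H]1CC=CC[C@H](C(=O)CC)O1 | intermediate
12 | (2S,7R)-7-[(1R)-1-hydroxypropyl]-N,N-dimethyl-2,3,6,7-tetrahydrooxepine-2-carboxamide | CN(C)C(=O)[C@@H]1CC=CC[C@H]([C@H](O)CC)O1 | intermediate
13 | (2S,7R)-N,N-dimethyl-7-[(1R)-1-(triethylsilyloxy)propyl]-2,3,6,7-tetrahydrooxepine-2-carboxamide | CN(C)C(=O)[C@@H]1CC=CC[C@H]([C@H](O[Si](CC)(CC)CC)CC)O1 | intermediate
14 | (2S,7R)-7-[(1R)-1-(triethylsilyloxy)propyl]-2,3,6,7-tetrahydrooxepine-2-carbaldehyde | O=C[C@@H]1CC=CC[C@H]([C@H](O[Si](CC)(CC)CC)CC)O1 | intermediate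
15 | (1S)-1-{(2S,7R)-7-[(1R)-1-(triethylsilyloxy)propyl]-2,3,6,7-tetrahydrooxepin-2-yl}but-3-yn-1-ol | C#CC[C@H](O)[C@@H]1CC=CC[C@H]([C@H](O[Si](CC)(CC)CC)CC)O1 | intermediate
16 | (1S)-1-{(2S,7R)-7-[(1R)-1-(triethylsilyloxy)propyl]-2,3,6,7-tetrahydrooxepin-2-yl}-6-(triisopropylsilyl)hexa-3,5-diyn-1-ol | CC(C)[Si](C#CC#CC[C@H](O)[C@@H]1CC=CC[C@H]([C@H](O[Si](CC)(CC)CC)CC)O1)(C(C)C)C(C)C | intermediate
17 | (1S,3Z)-1-{(2S,7R)-7-[(1R)-1-(triethylsilyloxy)propyl]-2,3,6,7-tetrahydrooxepin-2-yl}-6-(triisopropylsilyl)hex-3-en-5-yn-1-ol | CC(C)[Si](C#C/C=C\C[C@H](O)[C@@H]1CC=CC[C@H]([C@H](O[Si](CC)(CC)CC)CC)O1)(C(C)C)C(C)C | intermediate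
18 | (1S,3Z)-1-{(2S,7R)-7-[(1R)-1-(triethylsilyloxy)propyl]-2,3,6,7-tetrahydrooxepin-2-yl}-6-(triisopropylsilyl)hex-3-en-5-yn-1-yl acetate | CC(C)[Si](C#C/C=C\C[C@H](OC(C)=O)[C@@H]1CC=CC[C@H]([C@H](O[Si](CC)(CC)CC)CC)O1)(C(C)C)C(C)C | intermediate
19 | (1S,3Z)-1-{(2S,7R)-7-[(1R)-1-hydroxypropyl]-2,3,6,7-tetrahydrooxepin-2-yl}hex-3-en-5-yn-1-yl acetate | C#C/C=C\C[C@H](OC(C)=O)[C@@H]1CC=CC[C@H]([C@H](O)CC)O1 | intermediate
20 | (1S,3Z)-1-{(2S,7R)-7-[(1S)-1-bromopropyl]-2,3,6,7-tetrahydrooxepin-2-yl}hex-3-en-5-yn-1-yl acetate | C#C/C=C\C[C@H](OC(C)=O)[C@@H]1CC=CC[C@H]([C@@H](Br)CC)O1 | target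

**Step count**

Total steps: 15. Longest linear sequence: 14 steps (steps 1, 2 and 4 to 15; step 3 prepares 7 on a side branch).

**Steps most likely to fail**

Step 4. The second stage may be diverted by proton transfer at the imide α-carbon, by acyl transfer from the auxiliary to the amide enolate or by intermolecular alkylation, and the facial selectivity of the ring closure may be poor with an acyl imide on the neighbouring ether carbon. The fallback sets out from 5 and 7 and returns at 13: the two bonds are made in separate operations, with the ring closed only after the imide has been replaced. The first stage alone is run and quenched, and 8 is isolated. LiBH4 (THF, one equivalent of water, 0 °C) removes the auxiliary and should give 2-{[(2R,4Z)-6-chloro-1-hydroxyhex-4-en-2-yl]oxy}-N,N-dimethylacetamide F1. Oxidation with TEMPO (cat.) and PhI(OAc)2 in CH2Cl2 should give 2-{[(2R,4Z)-6-chloro-1-oxohex-4-en-2-yl]oxy}-N,N-dimethylacetamide F2. Chelation-controlled addition of EtMgBr (MgBr2·OEt2, CH2Cl2, −78 °C) should give 2-{[(3R,4R,6Z)-8-chloro-3-hydroxyoct-6-en-4-yl]oxy}-N,N-dimethylacetamide F3. Et3SiCl and imidazole should give 2-{[(3R,4R,6Z)-8-chloro-3-(triethylsilyloxy)oct-6-en-4-yl]oxy}-N,N-dimethylacetamide F4. KN(SiMe3)2 (THF, −78 °C) should then close the oxepene by intramolecular amide enolate alkylation on a substrate of the established type, giving 13.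

Step 12. The semi-reduction may stall, may run on to the diene, or may attack the wrong triple bond. The fallback sets out from 15 and returns at 17, building the Z-olefin before the second alkyne is attached. N-Iodosuccinimide with AgNO3 (cat.) in acetone should give (1S)-4-iodo-1-{(2S,7R)-7-[(1R)-1-(triethylsilyloxy)propyl]-2,3,6,7-tetrahydrooxepin-2-yl}but-3-yn-1-ol F5. Diimide, generated from 2-nitrobenzenesulfonyl hydrazide and Et3N, should reduce the iodoalkyne to (1S,3Z)-4-iodo-1-{(2S,7R)-7-[(1R)-1-(triethylsilyloxy)propyl]-2,3,6,7-tetrahydrooxepin-2-yl}but-3-en-1-ol F6. Sonogashira coupling with ethynyltriisopropylsilane (Pd(PPh3)4, CuI, i-Pr2NH) should give 17 with the olefin geometry retained.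

Step 15. Displacement at the hindered C13 may be overtaken by participation of the ring oxygen (retention or ring rearrangement) or by elimination at 70 °C. The fallback sets out from 19 and returns at 20, separating activation from displacement. ClCH2SO2Cl and 2,6-lutidine (CH2Cl2, 0 °C) should give (1S,3Z)-1-{(2S,7R)-7-[(1R)-1-{[(chloromethyl)sulfonyl]oxy}propyl]-2,3,6,7-tetrahydrooxepin-2-yl}hex-3-en-5-yn-1-yl acetate F7. Bu4NBr in toluene at moderate temperature should then displace this very good leaving group with inversion to give 20.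

**Further compounds**

F1 | step 4 | 2-{[(2R,4Z)-6-chloro-1-hydroxyhex-4-en-2-yl]oxy}-N,N-dimethylacetamide | CN(C)C(=O)CO[C@H](C/C=C\CCl)CO
F2 | step 4 | 2-{[(2R,4Z)-6-chloro-1-oxohex-4-en-2-yl]oxy}-N,N-dimethylacetamide | CN(C)C(=O)CO[C@H](C/C=C\CCl)C=O
F3 | step 4 | 2-{[(3R,4R,6Z)-8-chloro-3-hydroxyoct-6-en-4-yl]oxy}-N,N-dimethylacetamide | CN(C)C(=O)CO[C@H](C/C=C\CCl)[C@H](O)CC
F4 | step 4 | 2-{[(3R,4R,6Z)-8-chloro-3-(triethylsilyloxy)oct-6-en-4-yl]oxy}-N,N-dimethylacetamide | CN(C)C(=O)CO[C@H](C/C=C\CCl)[C@H](O[Si](CC)(CC)CC)CC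
F5 | step 12 | (1S)-4-iodo-1-{(2S,7R)-7-[(1R)-1-(triethylsilyloxy)propyl]-2,3,6,7-tetrahydrooxepin-2-yl}but-3-yn-1-ol | IC#CC[C@H](O)[C@@H]1CC=CC[C@H]([C@H](O[Si](CC)(CC)CC)CC)O1
F6 | step 12 | (1S,3Z)-4-iodo-1-{(2S,7R)-7-[(1R)-1-(triethylsilyloxy)propyl]-2,3,6,7-tetrahydrooxepin-2-yl}but-3-en-1-ol | I/C=C\C[C@H](O)[C@@H]1CC=CC[C@H]([C@H](O[Si](CC)(CC)CC)CC)O1
F7 | step 15 | (1S,3Z)-1-{(2S,7R)-7-[(1R)-1-{[(chloromethyl)sulfonyl]oxy}propyl]-2,3,6,7-tetrahydrooxepin-2-yl}hex-3-en-5-yn-1-yl acetate | C#C/C=C\C[C@H](OC(C)=O)[C@@H]1CC=CC[C@H]([C@H](OS(=O)(=O)CCl)CC)O1
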